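**Retrosynthetic overview**
- The target is unmasked last by hydrogenolysis of the 3- and 5-benzyl ethers of a 3,5-bis(benzyloxy)flavone.
- Ring C is the only ring built. Cutting C4a–C4 and O1–C2 gives a ring A phenol (5-benzyloxy-2,3-dimethoxyphenol) and a three-carbon keto ester carrying ring B and the 3-oxygen; the two are joined in one solvent-free thermal Mentzer annulation.
- The strategy rests on C4a of ring A. It is the single unsubstituted carbon ortho to the oxygen that becomes O1 (C8 carries a methoxy group), and it is activated by the ortho 5-oxygen and the para 7-methoxy group. With the 5-oxygen capped, only the 5,7,8 pattern can close.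
- The phenol comes from 3-hydroxy-4,5-dimethoxybenzaldehyde by MOM protection, Baeyer–Villiger oxidation with methanolysis, benzylation and MOM removal. The keto ester comes from enolate aroylation of ethyl benzyloxyacetate.
- Rings A and B are purchased; ring C is closed in the penultimate step.

Key step: step 6

Remark: compounds 1, 7 and 8 are taken as commercial. Keto ester 9 is made and used as the racemate; its one stereocentre becomes the sp2 carbon C3 of ring C, and the target is achiral.

**Step 1**
Reactants: 1 3-hydroxy-4,5-dimethoxybenzaldehyde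
Product: 2 3,4-dimethoxy-5-(methoxymethoxy)benzaldehyde
Conditions: MOMCl (1.3 equiv), iPr2NEt (1.6 equiv), CH2Cl2, 0 °C to rt
Reagents that add atoms: chloromethyl methyl ether (MOMCl), COCCl
Why: O-alkylation of the phenol by the reactive alpha-chloro ether under amine base (Williamson type) should be clean, and the resulting acetal masks this oxygen through the peracid and benzylation steps.

**Step 2**
Reactants: 2 3,4-dimethoxy-5-(methoxymethoxy)benzaldehyde
Product: 4 3,4-dimethoxy-5-(methoxymethoxy)phenol, via aryl formate 3 (not isolated)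
Conditions: mCPBA (1.3 equiv), CH2Cl2, 0 °C to rt; aq Na2S2O3/NaHCO3 wash; then K2CO3 (0.2 equiv), MeOH, rt, N2
Reagents that add atoms: 3-chloroperoxybenzoic acid (mCPBA), OOC(=O)c1cccc(Cl)c1
Why: Baeyer–Villiger oxidation with aryl migration, favoured by the para methoxy group, should give the aryl formate, which is transesterified by methanol under mild carbonate catalysis without touching the MOM acetal.

**Step 3**
Reactants: 4 3,4-dimethoxy-5-(methoxymethoxy)phenol
Product: 5 1-benzyloxy-3,4-dimethoxy-5-(methoxymethoxy)benzene
Conditions: BnBr (1.2 equiv), K2CO3 (1.5 equiv), DMF, rt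
Reagents that add atoms: benzyl bromide, BrCc1ccccc1
Why: Williamson ether synthesis of the only free phenoxide with a primary benzylic bromide should install the future 5-O-benzyl group without competition.

**Step 4**
Reactants: 5 1-benzyloxy-3,4-dimethoxy-5-(methoxymethoxy)benzene
Product: 6 5-benzyloxy-2,3-dimethoxyphenol
Conditions: conc. HCl (cat.), MeOH, 45 °C
Reagents that add atoms: none
Why: Acid-catalysed acetal exchange in a large excess of methanol cleaves the MOM ether and traps the methoxymethyl cation as dimethoxymethane, while benzyl and methyl aryl ethers are stable to dilute acid.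

**Step 5**
Reactants: 7 ethyl benzyloxyacetate (2.1 equiv); 8 3,4,5-trimethoxybenzoyl chloride (1.0 equiv)
Product: 9 racemic ethyl 2-benzyloxy-3-oxo-3-(3,4,5-trimethoxyphenyl)propanoate
Conditions: LiN(iPr)2 (LDA, commercial solution, 2.1 equiv), THF, −78 °C; 8 in THF added dropwise, −78 °C; AcOH quench at −78 °C
Reagents that add atoms: none
Why: Crossed Claisen-type C-acylation of the chelated lithium enolate of the alkoxyacetate by the aroyl chloride should give the beta-keto ester; the second equivalent of enolate deprotonates the more acidic product and so prevents a second aroylation, and the new stereocentre is formed without control (racemic).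

**Step 6**
Reactants: 6 5-benzyloxy-2,3-dimethoxyphenol (1.0 equiv); 9 racemic ethyl 2-benzyloxy-3-oxo-3-(3,4,5-trimethoxyphenyl)propanoate (1.5 equiv)
Product: 13 3,5-bis(benzyloxy)-7,8-dimethoxy-2-(3,4,5-trimethoxyphenyl)-4H-chromen-4-one, via acylketene 10 (not isolated), via aryl ester 11 (not isolated), via hydroxyaryl 1,3-diketone 12 (not isolated)
Conditions: neat melt, 200–220 °C, slow Ar stream to carry off EtOH and H2O (or sealed-vessel microwave heating at the same temperature for minutes)
Reagents that add atoms: none
Why: On heating, the enol of 9 should expel ethanol through a six-membered transition state to give acylketene 10; the phenol oxygen of 6 captures the ketene carbon to give aryl ester 11, and a thermal ortho acyl shift of Fries type to the only free ortho carbon gives diketone 12 and the C4a–C4 bond. The phenol oxygen then adds to the aryl ketone carbonyl in a 6-exo-trig closure and the hemiketal loses water, which forms O1–C2 and the 4-pyranone ring C with the benzyloxy group already on C3. The closest known reaction type is the Mentzer pyrone synthesis of flavones from electron-rich phenols and aroylacetates, the acid-free relative of the Simonis chromone synthesis. No stereocentre is created, since the racemic carbon of 9 ends as the sp2 carbon C3. Chromone formation must win over 4-arylcoumarin formation, and acid-free heating secures this because the former ester carbon, as a ketene, is the electrophile that reaches the ring, whereas the aryl ketone is hindered by the alpha-benzyloxy group and deactivated by its trimethoxyphenyl donor. Ortho acylation must win over para acylation, and this is secured by delivery of the acyl group from the phenol oxygen, by the methoxy group that blocks C8 and by the benzyl cap on the 5-oxygen, so that only the 5,7,8 isomer can close.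

**Step 7**
Reactants: 13 3,5-bis(benzyloxy)-7,8-dimethoxy-2-(3,4,5-trimethoxyphenyl)-4H-chromen-4-one
Product: 14 3,5-dihydroxy-7,8-dimethoxy-2-(3,4,5-trimethoxyphenyl)-4H-chromen-4-one (3,5-dihydroxy-7,8,3',4',5'-pentamethoxyflavone)
Conditions: H2 (1 atm), Pd/C (10% palladium on carbon), EtOAc–MeOH, rt
Reagents that add atoms: none
Why: Catalytic hydrogenolysis should cleave both benzylic C–O bonds, while the aryl methyl ethers and the conjugated 4-pyranone are inert at ambient pressure and temperature.

**Compound list**
1 | 3-hydroxy-4,5-dimethoxybenzaldehyde | COc1cc(C=O)cc(O)c1OC | starting material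
2 | 3,4-dimethoxy-5-(methoxymethoxy)benzaldehyde | COCOc1cc(C=O)cc(OC)c1OC | intermediate
3 | 3,4-dimethoxy-5-(methoxymethoxy)phenyl formate | COCOc1cc(OC=O)cc(OC)c1OC | intermediate (not isolated)
4 | 3,4-dimethoxy-5-(methoxymethoxy)phenol | COCOc1cc(O)cc(OC)c1OC | intermediate
5 | 1-benzyloxy-3,4-dimethoxy-5-(methoxymethoxy)benzene | COCOc1cc(OCc2ccccc2)cc(OC)c1OC | intermediate
6 | 5-benzyloxy-2,3-dimethoxyphenol | COc1cc(OCc2ccccc2)cc(O)c1OC | intermediate
7 | ethyl benzyloxyacetate | CCOC(=O)COCc1ccccc1 | starting material
8 | 3,4,5-trimethoxybenzoyl chloride | COc1cc(C(=O)Cl)cc(OC)c1OC | starting material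
9 | racemic ethyl 2-benzyloxy-3-oxo-3-(3,4,5-trimethoxyphenyl)propanoate | CCOC(=O)C(OCc1ccccc1)C(=O)c1cc(OC)c(OC)c(OC)c1 | intermediate
10 | 2-benzyloxy-3-oxo-3-(3,4,5-trimethoxyphenyl)prop-1-en-1-one (aroyl(benzyloxy)ketene) | O=C=C(OCc1ccccc1)C(=O)c1cc(OC)c(OC)c(OC)c1 | intermediate (not isolated)
11 | 5-benzyloxy-2,3-dimethoxyphenyl 2-benzyloxy-3-oxo-3-(3,4,5-trimethoxyphenyl)propanoate (racemic) | COc1cc(OCc2ccccc2)cc(OC(=O)C(OCc2ccccc2)C(=O)c2cc(OC)c(OC)c(OC)c2)c1OC | intermediate (not isolated)
12 | 1-(6-benzyloxy-2-hydroxy-3,4-dimethoxyphenyl)-2-benzyloxy-3-(3,4,5-trimethoxyphenyl)propane-1,3-dione (racemic) | COc1cc(OCc2ccccc2)c(C(=O)C(OCc2ccccc2)C(=O)c2cc(OC)c(OC)c(OC)c2)c(O)c1OC | intermediate (not isolated)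
13 | 3,5-bis(benzyloxy)-7,8-dimethoxy-2-(3,4,5-trimethoxyphenyl)-4H-chromen-4-one | COc1cc(-c2oc3c(OC)c(OC)cc(OCc4ccccc4)c3c(=O)c2OCc2ccccc2)cc(OC)c1OC | intermediate
14 | 3,5-dihydroxy-7,8-dimethoxy-2-(3,4,5-trimethoxyphenyl)-4H-chromen-4-one | COc1cc(-c2oc3c(OC)c(OC)cc(O)c3c(=O)c2O)cc(OC)c1OC | target

**Step count**
Total step count: 7.
Longest linear sequence: 6 steps (steps 1, 2, 3, 4, 6, 7); step 5 is a one-step side branch.

**Steps most likely to fail, riskiest first**

Step 6. Loss of ethanol from the alpha-benzyloxy keto ester may be slow, so ketene dimerisation, thermolysis or migration of the benzyl ethers, or acylation para to the hydroxyl (which cannot cyclise) may outrun the ortho C-acylation. Partial loss of the 5-O-benzyl group alone would be harmless, since step 7 removes it anyway. The fallback makes the same two bonds stepwise at low temperature by a Baker–Venkataraman sequence; it sets out from 5 and comes back at 13. Directed ortho-lithiation of 5 at the carbon between the MOM ether and the benzyl ether (n-BuLi, THF, 0 °C), then acylation with 2-(benzyloxy)-N-methoxy-N-methylacetamide, should give 1-[6-benzyloxy-3,4-dimethoxy-2-(methoxymethoxy)phenyl]-2-(benzyloxy)ethan-1-one F1. Cleavage of the MOM ether (cat. HCl, MeOH) should give 1-(6-benzyloxy-2-hydroxy-3,4-dimethoxyphenyl)-2-(benzyloxy)ethan-1-one F2. O-Aroylation with 8 in pyridine should give 3-benzyloxy-2-(2-benzyloxyacetyl)-5,6-dimethoxyphenyl 3,4,5-trimethoxybenzoate F3. Treatment with KOtBu in THF should then move the aroyl group from oxygen to the ketone alpha-carbon and give diketone 12, here isolated. Cyclodehydration (TsOH cat., toluene, 80 °C) should give 13.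

Step 5. The acid chloride may acylate the enolate at oxygen, or acylate the enolate of the product a second time. The benzyloxy enolate may also self-condense or undergo a [1,2]-Wittig shift if the temperature rises. The fallback builds the keto ester first and introduces the 2-oxygen afterwards by carbenoid O–H insertion; it sets out from 8 and comes back at 9. Acylation of potassium ethyl malonate with 8 (MgCl2, Et3N, MeCN) should give, after aqueous HCl, 2-(ethoxycarbonyl)-3-oxo-3-(3,4,5-trimethoxyphenyl)propanoic acid F4, which is not isolated and decarboxylates to ethyl 3-oxo-3-(3,4,5-trimethoxyphenyl)propanoate F5. Regitz diazo transfer with 4-acetamidobenzenesulfonyl azide (p-ABSA) and Et3N in MeCN should give ethyl 2-diazo-3-oxo-3-(3,4,5-trimethoxyphenyl)propanoate F6. Insertion of the derived rhodium carbenoid into the O–H bond of benzyl alcohol (Rh2(OAc)4 cat., BnOH, CH2Cl2, 40 °C) should give 9.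

Step 2. The 4-methoxy group lies between two ortho substituents and is twisted out of conjugation, so aryl migration in the Criegee adduct may lose to hydride migration and give the benzoic acid. The 3-chlorobenzoic acid formed may also strip the MOM acetal. The fallback replaces the aldehyde by a methyl ketone, in which no hydride can migrate and aryl migrates far better than methyl; it sets out from 2 and comes back at 4. Addition of MeMgBr (THF, 0 °C) should give racemic 1-[3,4-dimethoxy-5-(methoxymethoxy)phenyl]ethan-1-ol F7. Benzylic oxidation with MnO2 in CH2Cl2 should give 1-[3,4-dimethoxy-5-(methoxymethoxy)phenyl]ethan-1-one F8. Baeyer–Villiger oxidation with mCPBA buffered by NaHCO3 should give 3,4-dimethoxy-5-(methoxymethoxy)phenyl acetate F9. Methanolysis (K2CO3 cat., MeOH) should give 4.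

**Further compounds**
F1 | step 6 | 1-[6-benzyloxy-3,4-dimethoxy-2-(methoxymethoxy)phenyl]-2-(benzyloxy)ethan-1-one | COCOc1c(C(=O)COCc2ccccc2)c(OCc2ccccc2)cc(OC)c1OC
F2 | step 6 | 1-(6-benzyloxy-2-hydroxy-3,4-dimethoxyphenyl)-2-(benzyloxy)ethan-1-one | COc1cc(OCc2ccccc2)c(C(=O)COCc2ccccc2)c(O)c1OC
F3 | step 6 | 3-benzyloxy-2-(2-benzyloxyacetyl)-5,6-dimethoxyphenyl 3,4,5-trimethoxybenzoate | COc1cc(OCc2ccccc2)c(C(=O)COCc2ccccc2)c(OC(=O)c2cc(OC)c(OC)c(OC)c2)c1OC
F4 | step 5 | 2-(ethoxycarbonyl)-3-oxo-3-(3,4,5-trimethoxyphenyl)propanoic acid (racemic) | CCOC(=O)C(C(=O)O)C(=O)c1cc(OC)c(OC)c(OC)c1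
F5 | step 5 | ethyl 3-oxo-3-(3,4,5-trimethoxyphenyl)propanoate | CCOC(=O)CC(=O)c1cc(OC)c(OC)c(OC)c1
F6 | step 5 | ethyl 2-diazo-3-oxo-3-(3,4,5-trimethoxyphenyl)propanoate | CCOC(=O)C(=[N+]=[N-])C(=O)c1cc(OC)c(OC)c(OC)c1
F7 | step 2 | racemic 1-[3,4-dimethoxy-5-(methoxymethoxy)phenyl]ethan-1-ol | COCOc1cc(C(C)O)cc(OC)c1OC
F8 | step 2 | 1-[3,4-dimethoxy-5-(methoxymethoxy)phenyl]ethan-1-one | COCOc1cc(C(C)=O)cc(OC)c1OC
F9 | step 2 | 3,4-dimethoxy-5-(methoxymethoxy)phenyl acetate | COCOc1cc(OC(C)=O)cc(OC)c1OC
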